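**Retrosynthetic overview**
- Last operations: removal of the 4'-O-silyl group, then chelation-controlled cleavage of the 5-OMe (peri to C4=O) of a 6-hydroxy-5,7-dimethoxyflavone.
- Only the C ring (pyranone) is built. C4–C4a comes from a new redox-neutral C–H alkynoylation of symmetric 2,6-dimethoxy-1,4-benzoquinone (the A ring; its para O6/O1 pattern is a masked hydroquinone) with an aryl ynal. O1–C2 follows in the same flask by 6-endo-dig oxa-Michael closure.
- The aryl ynal (B ring plus C2, C3, C4) comes from Sonogashira coupling of a 4-iodo-2,5-dimethoxyphenyl silyl ether with propargyl alcohol, then MnO2 oxidation; the iodide comes from para-iodination of 2,5-dimethoxyphenol.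
- Ring order: A and B rings are bought as benzenoid building blocks; the C ring is closed in step 5.

Assumption: the target has no stereocentre and no configurationally stable axis (it is achiral), so no enantiocontrol is needed; 2,5-dimethoxyphenol, propargyl alcohol and 2,6-dimethoxy-1,4-benzoquinone are taken as commercial.

**Route**

Step 1
Reactants: 1 2,5-dimethoxyphenol
Product: 2 4-iodo-2,5-dimethoxyphenol
Conditions: NIS (1.0 equiv), MeCN, 0 °C to rt, dark
Reagents that add atoms: N-iodosuccinimide, O=C1CCC(=O)N1I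
Why: Electrophilic aromatic iodination; the free OH directs para (C4, also ortho to the 5-OMe, the usual halogenation site of 1,2,4-trioxygenated benzenes), whereas C6 is flanked by two substituents and C3 is activated by one OMe only.

Step 2
Reactants: 2 4-iodo-2,5-dimethoxyphenol
Product: 3 tert-butyl(4-iodo-2,5-dimethoxyphenoxy)dimethylsilane
Conditions: TBSCl (1.2 equiv), imidazole (2 equiv), DMF, rt
Reagents that add atoms: tert-butyldimethylsilyl chloride, CC(C)(C)[Si](C)(C)Cl
Why: Standard silylation of a phenol; the silyl ether removes the radical-quenching phenolic O–H and, unlike a benzyl or MOM ether, has no weak C–H bond that could compete in the hydrogen-atom-transfer step 5.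

Step 3
Reactants: 3 tert-butyl(4-iodo-2,5-dimethoxyphenoxy)dimethylsilane; 4 prop-2-yn-1-ol (propargyl alcohol)
Product: 5 3-[4-(tert-butyldimethylsilyloxy)-2,5-dimethoxyphenyl]prop-2-yn-1-ol
Conditions: 4 (1.5 equiv), PdCl2(PPh3)2 (3 mol%), CuI (5 mol%), Et3N/THF, 50 °C, Ar
Reagents that add atoms: none
Why: Sonogashira coupling of an aryl iodide with a terminal alkyne; the aryl silyl ether and the free primary alcohol are tolerated under Et3N at 50 °C.

Step 4
Reactants: 5 3-[4-(tert-butyldimethylsilyloxy)-2,5-dimethoxyphenyl]prop-2-yn-1-ol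
Product: 6 3-[4-(tert-butyldimethylsilyloxy)-2,5-dimethoxyphenyl]prop-2-ynal
Conditions: activated MnO2 (10 equiv), CH2Cl2, rt
Reagents that add atoms: none
Why: Activated MnO2 selectively oxidises propargylic alcohols to ynals without going on to the acid and leaves the aryl silyl ether and the methyl ethers untouched.

Step 5
Reactants: 6 3-[4-(tert-butyldimethylsilyloxy)-2,5-dimethoxyphenyl]prop-2-ynal; 7 2,6-dimethoxy-1,4-benzoquinone
Product: 9 2-[4-(tert-butyldimethylsilyloxy)-2,5-dimethoxyphenyl]-6-hydroxy-5,7-dimethoxy-4H-chromen-4-one, via acylhydroquinone ynone 8 (not isolated)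
Conditions: 7 (1.5 equiv, added in portions), (nBu4N)4[W10O32] (2 mol%), degassed MeCN, 390 nm LEDs, 25 °C, Ar; then DMAP (30 mol%), 50 °C, dark
Reagents that add atoms: none
Why: Proposed new method: a redox-neutral photocatalytic C–H alkynoylation of an alkoxy-p-benzoquinone by an ynal, telescoped with ring closure; excited decatungstate (or triplet 7 itself, which absorbs at the same wavelength) abstracts the formyl hydrogen of 6 to give a σ-alkynoyl radical that cannot decarbonylate, this nucleophilic radical adds to the only kind of free ring carbon of the symmetric, electrophilic quinone (C3, giving a captodatively stabilised α-methoxy enoxyl radical, so only one regioisomer is possible), tautomerisation and back hydrogen-atom transfer from the reduced polyoxometalate (or from a semiquinone) give acylhydroquinone 8, whose acyl group makes it harder to oxidise than 2,6-dimethoxyhydroquinone so that excess 7 does not re-oxidise it, and DMAP then triggers the known 6-endo-dig oxa-Michael addition of the chelated ortho OH to the ynone, which closes the pyranone; the closest known reaction types are the photo-Friedel–Crafts (Klinger) acylation of unsubstituted benzo- and naphthoquinones with simple aldehydes and the decatungstate hydroacylation of electron-poor alkenes, to my knowledge not shown for ynals or for dialkoxyquinones, nor merged with flavone ring closure.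

Step 6
Reactants: 9 2-[4-(tert-butyldimethylsilyloxy)-2,5-dimethoxyphenyl]-6-hydroxy-5,7-dimethoxy-4H-chromen-4-one
Product: 10 6-hydroxy-2-(4-hydroxy-2,5-dimethoxyphenyl)-5,7-dimethoxy-4H-chromen-4-one
Conditions: TBAF (1.1 equiv), AcOH (1.2 equiv), THF, 0 °C
Reagents that add atoms: none
Why: Fluoride-mediated cleavage of an aryl silyl ether, driven by the Si–F bond; AcOH buffering keeps the phenols protonated so the flavone is not exposed to base and air.

Step 7
Reactants: 10 6-hydroxy-2-(4-hydroxy-2,5-dimethoxyphenyl)-5,7-dimethoxy-4H-chromen-4-one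
Product: 11 5,6-dihydroxy-2-(4-hydroxy-2,5-dimethoxyphenyl)-7-methoxy-4H-chromen-4-one (target)
Conditions: BCl3 (1 M in CH2Cl2, 4 equiv), CH2Cl2, −78 to 0 °C, Ar; then aq. HCl
Reagents that add atoms: none
Why: Lewis-acid ether cleavage under chelation control: boron bound to the C4 carbonyl forms a six-membered chelate with the peri 5-OMe oxygen (held further by the neighbouring 6-O–B), so chloride demethylates only this ether at low temperature, while the 7-, 2'- and 5'-OMe groups, which cannot chelate to the carbonyl, stay.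

**Compound list**
1 | 2,5-dimethoxyphenol | COc1ccc(OC)c(O)c1 | starting material
2 | 4-iodo-2,5-dimethoxyphenol | COc1cc(O)c(OC)cc1I | intermediate
3 | tert-butyl(4-iodo-2,5-dimethoxyphenoxy)dimethylsilane | COc1cc(O[Si](C)(C)C(C)(C)C)c(OC)cc1I | intermediate
4 | prop-2-yn-1-ol (propargyl alcohol) | C#CCO | starting material
5 | 3-[4-(tert-butyldimethylsilyloxy)-2,5-dimethoxyphenyl]prop-2-yn-1-ol | COc1cc(O[Si](C)(C)C(C)(C)C)c(OC)cc1C#CCO | intermediate
6 | 3-[4-(tert-butyldimethylsilyloxy)-2,5-dimethoxyphenyl]prop-2-ynal | COc1cc(O[Si](C)(C)C(C)(C)C)c(OC)cc1C#CC=O | intermediate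
7 | 2,6-dimethoxy-1,4-benzoquinone | COC1=CC(=O)C=C(OC)C1=O | starting material
8 | 1-(3,6-dihydroxy-2,4-dimethoxyphenyl)-3-[4-(tert-butyldimethylsilyloxy)-2,5-dimethoxyphenyl]prop-2-yn-1-one (not isolated) | COc1cc(O)c(C(=O)C#Cc2cc(OC)c(O[Si](C)(C)C(C)(C)C)cc2OC)c(OC)c1O | intermediate
9 | 2-[4-(tert-butyldimethylsilyloxy)-2,5-dimethoxyphenyl]-6-hydroxy-5,7-dimethoxy-4H-chromen-4-one | COc1cc2oc(-c3cc(OC)c(O[Si](C)(C)C(C)(C)C)cc3OC)cc(=O)c2c(OC)c1O | intermediate
10 | 6-hydroxy-2-(4-hydroxy-2,5-dimethoxyphenyl)-5,7-dimethoxy-4H-chromen-4-one | COc1cc2oc(-c3cc(OC)c(O)cc3OC)cc(=O)c2c(OC)c1O | intermediate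
11 | 5,6-dihydroxy-2-(4-hydroxy-2,5-dimethoxyphenyl)-7-methoxy-4H-chromen-4-one (achiral) | COc1cc(-c2cc(=O)c3c(O)c(O)c(OC)cc3o2)c(OC)cc1O | target

**Step count and risks**

Total step count: 7. Longest linear sequence: 7 steps (1 to 11); 4 and 7 enter as bought fragments.

Steps most likely to fail:

Step 5 (the proposed new step). The risks are slow hydrogen abstraction from the electron-poor formyl C–H, electron-transfer quenching by the electron-rich aryl ring, O- instead of C-acylation, light screening by 7, and photo-oxidation of 8. The fallback uses known chemistry only, sets out from 7 and 6, and comes back to the route at 8. Quinone 7 is reduced with aqueous Na2S2O4 to 2,6-dimethoxybenzene-1,4-diol F1. NaH/MOMCl in DMF converts this into 1,3-dimethoxy-2,5-bis(methoxymethoxy)benzene F2. n-BuLi in THF at 0 °C deprotonates F2 between an OMe and an OMOM group (directed ortho-metalation; the two ring hydrogens are equivalent) to give [2,4-dimethoxy-3,6-bis(methoxymethoxy)phenyl]lithium F3. At −78 °C this adds 1,2 to ynal 6 and, after NH4Cl quench, gives racemic 1-[2,4-dimethoxy-3,6-bis(methoxymethoxy)phenyl]-3-[4-(tert-butyldimethylsilyloxy)-2,5-dimethoxyphenyl]prop-2-yn-1-ol F4. MnO2 in CH2Cl2 oxidises it to 1-[2,4-dimethoxy-3,6-bis(methoxymethoxy)phenyl]-3-[4-(tert-butyldimethylsilyloxy)-2,5-dimethoxyphenyl]prop-2-yn-1-one F5. ZnBr2/n-PrSH in CH2Cl2 at 0 °C removes both MOM ethers without touching the aryl silyl ether and gives 8, which is closed to 9 with DMAP as in the second half of step 5.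

Step 7. The risk is over-demethylation at C7 or C5', assisted by boron bound to the free 6-OH and 4'-OH, or incomplete reaction. The fallback masks the phenols so that only carbonyl chelation can direct the cleavage; it sets out from 10 and comes back at 11. Ac2O/pyridine gives 2-(4-acetoxy-2,5-dimethoxyphenyl)-5,7-dimethoxy-4-oxo-4H-chromen-6-yl acetate F6. BCl3 in CH2Cl2 at −78 to 0 °C cleaves only the peri 5-OMe and gives 2-(4-acetoxy-2,5-dimethoxyphenyl)-5-hydroxy-7-methoxy-4-oxo-4H-chromen-6-yl acetate F7. Acid methanolysis (catalytic AcCl in MeOH, 40 °C, Ar) removes both acetates and gives 11.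

Step 4. The risk is that the electrophilic ynal degrades on MnO2 or on silica, or that MnO2 of variable activity stalls. The fallback avoids any oxidation by carrying the aldehyde through the coupling as an acetal; it sets out from 3 and comes back at 6. Sonogashira coupling of 3 with 3,3-diethoxyprop-1-yne (PdCl2(PPh3)2, CuI, Et3N, 50 °C) gives tert-butyl[4-(3,3-diethoxyprop-1-yn-1-yl)-2,5-dimethoxyphenoxy]dimethylsilane F8. Aqueous formic acid in CH2Cl2 at rt hydrolyses the acetal to 6.

Further compounds
F1 | step 5 | 2,6-dimethoxybenzene-1,4-diol | COc1cc(O)cc(OC)c1O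
F2 | step 5 | 1,3-dimethoxy-2,5-bis(methoxymethoxy)benzene | COCOc1cc(OC)c(OCOC)c(OC)c1
F3 | step 5 | [2,4-dimethoxy-3,6-bis(methoxymethoxy)phenyl]lithium | [Li]c1c(OC)c(OCOC)c(OC)cc1OCOC
F4 | step 5 | 1-[2,4-dimethoxy-3,6-bis(methoxymethoxy)phenyl]-3-[4-(tert-butyldimethylsilyloxy)-2,5-dimethoxyphenyl]prop-2-yn-1-ol (racemic) | COCOc1cc(OC)c(OCOC)c(OC)c1C(O)C#Cc1cc(OC)c(O[Si](C)(C)C(C)(C)C)cc1OC
F5 | step 5 | 1-[2,4-dimethoxy-3,6-bis(methoxymethoxy)phenyl]-3-[4-(tert-butyldimethylsilyloxy)-2,5-dimethoxyphenyl]prop-2-yn-1-one | COCOc1cc(OC)c(OCOC)c(OC)c1C(=O)C#Cc1cc(OC)c(O[Si](C)(C)C(C)(C)C)cc1OC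
F6 | step 7 | 2-(4-acetoxy-2,5-dimethoxyphenyl)-5,7-dimethoxy-4-oxo-4H-chromen-6-yl acetate | COc1cc2oc(-c3cc(OC)c(OC(C)=O)cc3OC)cc(=O)c2c(OC)c1OC(C)=O
F7 | step 7 | 2-(4-acetoxy-2,5-dimethoxyphenyl)-5-hydroxy-7-methoxy-4-oxo-4H-chromen-6-yl acetate | COc1cc2oc(-c3cc(OC)c(OC(C)=O)cc3OC)cc(=O)c2c(O)c1OC(C)=O
F8 | step 4 | tert-butyl[4-(3,3-diethoxyprop-1-yn-1-yl)-2,5-dimethoxyphenoxy]dimethylsilane | CCOC(OCC)C#Cc1cc(OC)c(O[Si](C)(C)C(C)(C)C)cc1OC
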